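The synthesis rests on cutting the enone olefin C1=C6 of the cyclohexenone ring (p-menthane numbering). This bond lies opposite the contiguous stereotriad C3–C4–C5, so closing it creates no stereocentre. In the open form its two ends are terminal olefins: an α-(silyloxymethyl)vinyl ketone (C7–C1–C2) and an allylic angelate (C5–C6). Ring-closing metathesis of octa-1,7-dien-3-one 17 should build the carbocycle and the trisubstituted enone in one neutral operation. The C2–C6 chain of 17 is C2–C6 of levoglucosenone. Its anhydro bridge and a derived γ-lactone (O5–C2) act as temporary rings that relay C5 to C4. After closure, iPr and OAng sit on one face and direct O3 to the other.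

Key step: step 11

Remark on numbering: p-menthane numbering of the target is used for all compounds. C1 is the olefinic carbon bearing C7H2OH, C2 the ketone, C3 the CH–O(epoxyangeloyl), C4 the CH–iPr, C5 the CH–OAng and C6 the olefinic CH. O3, O5 and O7 are the oxygens on C3, C5 and C7. Primed numbers refer to the C5 acids.
Assumption: (−)-levoglucosenone, angelic acid and 2-bromoprop-2-en-1-ol are taken as commercial.

Step 1
Reactants: 1 2-bromoprop-2-en-1-ol
Product: 2 [(2-bromoprop-2-en-1-yl)oxy](tert-butyl)dimethylsilane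
Conditions: TBSCl, imidazole, CH2Cl2, 0 °C to rt
Reagents that add atoms: tert-butyldimethylsilyl chloride, CC(C)(C)[Si](C)(C)Cl
Why: Routine imidazole-promoted O-silylation masks O7 so that the vinyl bromide can later be lithiated; no stereocentre is involved.

Step 2
Reactants: 3 angelic acid [(Z)-2-methylbut-2-enoic acid]
Product: 4 (Z)-2-methylbut-2-en-1-ol
Conditions: LiAlH4, Et2O, 0 °C to rt; aqueous NaOH work-up
Reagents that add atoms: none
Why: Hydride reduction of the carboxylic acid stops at the allylic alcohol and leaves the Z-trisubstituted olefin geometry untouched.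

Step 3
Reactants: 4 (Z)-2-methylbut-2-en-1-ol
Product: 5 [(2S,3R)-2,3-dimethyloxiran-2-yl]methanol
Conditions: Ti(OiPr)4 (cat.), L-(+)-diethyl tartrate (cat.), t-BuOOH, 4 Å MS, CH2Cl2, −20 °C
Reagents that add atoms: tert-butyl hydroperoxide, CC(C)(C)OO
Why: Sharpless asymmetric epoxidation, in which the L-(+)-tartrate/Ti complex delivers oxygen suprafacially to the olefin face that gives the (2S,3R)-epoxide, while the Z geometry fixes the cis relation of C4′H3 and CH2OH.

Step 4
Reactants: 5 [(2S,3R)-2,3-dimethyloxiran-2-yl]methanol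
Product: 6 (2R,3R)-2,3-dimethyloxirane-2-carboxylic acid (epoxyangelic acid)
Conditions: RuCl3 (cat.), NaIO4, MeCN/EtOAc/H2O, 0 °C to rt
Reagents that add atoms: sodium periodate, [Na+].[O-]I(=O)(=O)=O
Why: RuO4-catalysed oxidation of a primary alcohol to the acid tolerates the epoxide and touches neither stereocentre; the descriptor at C2′ changes from S to R only through the CIP ranking.

Step 5
Reactants: 7 (−)-levoglucosenone [(1S,5R)-6,8-dioxabicyclo[3.2.1]oct-2-en-4-one]
Product: 9 (1S,2R,5R)-2-isopropyl-6,8-dioxabicyclo[3.2.1]octan-4-one, via TMS enol ether 8 (not isolated)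
Conditions: i-PrMgCl, CuBr·SMe2 (10 mol %), TMSCl, THF, −78 °C; then 1 M HCl
Reagents that add atoms: isopropylmagnesium chloride, CC(C)[Mg]Cl
Why: TMSCl-accelerated copper-catalysed conjugate addition of the Grignard reagent; the 1,6-anhydro bridge (C6–O6) shields one face of the bicyclic enone, so iPr should enter C4 anti to C6, which sets C4 from C5.

Step 6
Reactants: 9 (1S,2R,5R)-2-isopropyl-6,8-dioxabicyclo[3.2.1]octan-4-one
Product: 11 (4R,5S)-5-(hydroxymethyl)-4-isopropyloxolan-2-one, via formate lactone 10 (not isolated)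
Conditions: mCPBA, CH2Cl2, rt; then HCl (cat.), MeOH, rt
Reagents that add atoms: 3-chloroperoxybenzoic acid, OOC(=O)c1cccc(Cl)c1
Why: Baeyer–Villiger oxidation in which the acetal carbon migrates; the acyloxy acetal collapses by acyl shift to O5 into the γ-lactone formate, and acid methanolysis frees O6H with C4 and C5 untouched.

Step 7
Reactants: 11 (4R,5S)-5-(hydroxymethyl)-4-isopropyloxolan-2-one
Product: 12 (2S,3R)-3-isopropyl-5-oxooxolane-2-carbaldehyde
Conditions: Dess–Martin periodinane, CH2Cl2, 0 °C to rt
Reagents that add atoms: none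
Why: Dess–Martin oxidation of the primary alcohol is neutral and spares the lactone; the trans C4/C5 arrangement is also the more stable one, so epimerisation at C5 is no threat.

Step 8
Reactants: 12 (2S,3R)-3-isopropyl-5-oxooxolane-2-carbaldehyde
Product: 13 (4R,5R)-5-ethenyl-4-isopropyloxolan-2-one
Conditions: Ph3PCH3Br, KHMDS, THF, −78 °C to 0 °C
Reagents that add atoms: methyltriphenylphosphonium bromide, C[P+](c1ccccc1)(c1ccccc1)c1ccccc1.[Br-]
Why: Wittig methylenation; the non-stabilised ylide reacts with the aldehyde far faster than with the lactone at low temperature and turns C6 into the vinyl group needed for metathesis.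

Step 9
Reactants: 2 [(2-bromoprop-2-en-1-yl)oxy](tert-butyl)dimethylsilane; 13 (4R,5R)-5-ethenyl-4-isopropyloxolan-2-one
Product: 15 (5R,6R)-2-{[(tert-butyldimethylsilyl)oxy]methyl}-6-hydroxy-5-isopropylocta-1,7-dien-3-one, via vinyllithium 14 (not isolated)
Conditions: 2, t-BuLi (2 equiv per 2), Et2O, −78 °C; then 13, −78 °C; AcOH quench at −78 °C
Reagents that add atoms: none
Why: Bromine–lithium exchange followed by 1,2-addition of the vinyllithium to the γ-lactone; the lithium lactolate persists at −78 °C so only one equivalent adds, and the quench frees the O5H enone, whose conjugated carbonyl disfavours the lactol form.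

Step 10
Reactants: 15 (5R,6R)-2-{[(tert-butyldimethylsilyl)oxy]methyl}-6-hydroxy-5-isopropylocta-1,7-dien-3-one; 3 angelic acid
Product: 17 (3R,4R)-7-{[(tert-butyldimethylsilyl)oxy]methyl}-4-isopropyl-6-oxoocta-1,7-dien-3-yl (Z)-2-methylbut-2-enoate, via mixed anhydride 16 (not isolated)
Conditions: 3, 2,4,6-trichlorobenzoyl chloride, Et3N, toluene, rt; then 15, toluene, 80 °C
Reagents that add atoms: none
Why: Yamaguchi-type mixed-anhydride esterification run without DMAP, the known way to form angelates without Z-to-E isomerisation; it traps the open hydroxy-enone form at O5 with retention at C5.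

Step 11
Reactants: 17 (3R,4R)-7-{[(tert-butyldimethylsilyl)oxy]methyl}-4-isopropyl-6-oxoocta-1,7-dien-3-yl (Z)-2-methylbut-2-enoate
Product: 18 (1S,6R)-3-{[(tert-butyldimethylsilyl)oxy]methyl}-6-isopropyl-4-oxocyclohex-2-en-1-yl (Z)-2-methylbut-2-enoate
Conditions: Hoveyda–Grubbs II (5–10 mol %), toluene (5 mM), 80 °C, Ar sparge
Reagents that add atoms: none
Why: Ring-closing olefin metathesis by the Chauvin mechanism: the Ru carbene loads on the monosubstituted C6 vinyl group, adds across the 1,1-disubstituted C1 methylene of the enone through a metallacyclobutane and releases ethene, so that C1=C6 forms irreversibly. The closest known reaction type is RCM of 2-substituted octa-1,7-dien-3-ones to 2-substituted cyclohex-2-enones with second-generation Ru catalysts. One ring is closed, the six-membered carbocycle C1–C6, joined head to head at the two CH2-capped olefin carbons, and within it the new olefin can only hold C2 and C5 cis. No stereocentre is created, and C4 and C5 ride on the tether untouched because the medium is neutral. The step needs chemoselection for the C1 methylene over the trisubstituted, electron-poor angelate olefin (closure there would give a butenolide) and over intermolecular cross-metathesis; the lower substitution at C1, the s-trans ester conformation, the branched C4/C5 tether and high dilution should secure it. Capping O5 as the angelate also removes the lactol form and any Ru-hydride isomerisation of a free allylic alcohol.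

Step 12
Reactants: 18 (1S,6R)-3-{[(tert-butyldimethylsilyl)oxy]methyl}-6-isopropyl-4-oxocyclohex-2-en-1-yl (Z)-2-methylbut-2-enoate
Product: 21 (1R,5S,6S)-3-{[(tert-butyldimethylsilyl)oxy]methyl}-5-hydroxy-6-isopropyl-4-oxocyclohex-2-en-1-yl (Z)-2-methylbut-2-enoate, via TMS dienol ether 19 (not isolated), via O3-TMS ketol 20 (not isolated)
Conditions: LDA, TMSCl (internal quench), THF, −78 °C; mCPBA, NaHCO3, CH2Cl2, −20 to 0 °C; citric acid, MeOH, 0 °C
Reagents that add atoms: 3-chloroperoxybenzoic acid, OOC(=O)c1cccc(Cl)c1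
Why: Rubottom oxidation of the kinetic cross-conjugated 2-silyloxydiene; LDA/TMSCl removes an α′ proton at C3 and the peracid attacks the electron-rich C2=C3 bond from the face opposite iPr (C4) and the pseudoaxial OAng (C5), which should place O3 trans to iPr, also the equatorial and more stable epimer.

Step 13
Reactants: 21 (1R,5S,6S)-3-{[(tert-butyldimethylsilyl)oxy]methyl}-5-hydroxy-6-isopropyl-4-oxocyclohex-2-en-1-yl (Z)-2-methylbut-2-enoate; 6 (2R,3R)-2,3-dimethyloxirane-2-carboxylic acid
Product: 22 O7-TBS ether of the target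
Conditions: DCC, DMAP (cat.), CH2Cl2, 0 °C to rt
Reagents that add atoms: none
Why: Steglich esterification of the secondary ketol with the epoxy acid proceeds with retention at C3, C2′ and C3′, and the mild conditions leave angelate, epoxide and silyl ether intact.

Step 14
Reactants: 22 O7-TBS ether of the target
Product: 23 (1R,5S,6R)-5-{[(2R,3R)-2,3-dimethyloxirane-2-carbonyl]oxy}-3-(hydroxymethyl)-6-isopropyl-4-oxocyclohex-2-en-1-yl (Z)-2-methylbut-2-enoate
Conditions: HF·pyridine, pyridine/THF, 0 °C
Reagents that add atoms: none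
Why: Buffered fluoride cleavage of the primary allylic TBS ether; esters, epoxy ester and enone are inert to HF·pyridine at 0 °C, and an acyl shift from O3 to O7 would need a seven-membered transition state.

Compound list
1 | 2-bromoprop-2-en-1-ol | C=C(Br)CO | starting material
2 | [(2-bromoprop-2-en-1-yl)oxy](tert-butyl)dimethylsilane | C=C(Br)CO[Si](C)(C)C(C)(C)C | intermediate
3 | angelic acid, (Z)-2-methylbut-2-enoic acid | C/C=C(/C)C(=O)O | starting material
4 | (Z)-2-methylbut-2-en-1-ol | C/C=C(/C)CO | intermediate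
5 | [(2S,3R)-2,3-dimethyloxiran-2-yl]methanol | OC[C@]1(C)O[C@@H]1C | intermediate
6 | (2R,3R)-2,3-dimethyloxirane-2-carboxylic acid | OC(=O)[C@]1(C)O[C@@H]1C | intermediate
7 | (−)-levoglucosenone | O=C1C=C[C@H]2CO[C@@H]1O2 | starting material
8 | TMS enol ether of 9 (iPr at C4 anti to the C6–O6 bridge) | C[Si](C)(C)OC1=C[C@H](C(C)C)[C@H]2CO[C@@H]1O2 | intermediate
9 | (1S,2R,5R)-2-isopropyl-6,8-dioxabicyclo[3.2.1]octan-4-one | O=C1C[C@H](C(C)C)[C@H]2CO[C@@H]1O2 | intermediate
10 | [(2S,3R)-3-isopropyl-5-oxooxolan-2-yl]methyl formate | O=C1C[C@H](C(C)C)[C@@H](COC=O)O1 | intermediate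
11 | (4R,5S)-5-(hydroxymethyl)-4-isopropyloxolan-2-one | O=C1C[C@H](C(C)C)[C@@H](CO)O1 | intermediate
12 | (2S,3R)-3-isopropyl-5-oxooxolane-2-carbaldehyde | O=C1C[C@H](C(C)C)[C@@H](C=O)O1 | intermediate
13 | (4R,5R)-5-ethenyl-4-isopropyloxolan-2-one | O=C1C[C@H](C(C)C)[C@@H](C=C)O1 | intermediate
14 | {3-[(tert-butyldimethylsilyl)oxy]prop-1-en-2-yl}lithium | [Li]C(=C)CO[Si](C)(C)C(C)(C)C | intermediate
15 | (5R,6R)-2-{[(tert-butyldimethylsilyl)oxy]methyl}-6-hydroxy-5-isopropylocta-1,7-dien-3-one | C=C(CO[Si](C)(C)C(C)(C)C)C(=O)C[C@H](C(C)C)[C@H](O)C=C | intermediate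
16 | (Z)-2-methylbut-2-enoic 2,4,6-trichlorobenzoic anhydride | C/C=C(/C)C(=O)OC(=O)c1c(Cl)cc(Cl)cc1Cl | intermediate
17 | (3R,4R)-7-{[(tert-butyldimethylsilyl)oxy]methyl}-4-isopropyl-6-oxoocta-1,7-dien-3-yl (Z)-2-methylbut-2-enoate | C=C(CO[Si](C)(C)C(C)(C)C)C(=O)C[C@H](C(C)C)[C@H](OC(=O)/C(C)=C\C)C=C | intermediate
18 | (1S,6R)-3-{[(tert-butyldimethylsilyl)oxy]methyl}-6-isopropyl-4-oxocyclohex-2-en-1-yl (Z)-2-methylbut-2-enoate (OAng cis to iPr) | C/C=C(/C)C(=O)O[C@@H]1C=C(CO[Si](C)(C)C(C)(C)C)C(=O)C[C@@H]1C(C)C | intermediate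
19 | cross-conjugated O2-TMS dienol ether of 18 (C2=C3 and C1=C6) | C/C=C(/C)C(=O)O[C@@H]1C=C(CO[Si](C)(C)C(C)(C)C)C(O[Si](C)(C)C)=C[C@@H]1C(C)C | intermediate
20 | O3-TMS ether of 21 | C/C=C(/C)C(=O)O[C@@H]1C=C(CO[Si](C)(C)C(C)(C)C)C(=O)[C@@H](O[Si](C)(C)C)[C@@H]1C(C)C | intermediate
21 | (1R,5S,6S)-3-{[(tert-butyldimethylsilyl)oxy]methyl}-5-hydroxy-6-isopropyl-4-oxocyclohex-2-en-1-yl (Z)-2-methylbut-2-enoate (O3H trans to iPr) | C/C=C(/C)C(=O)O[C@@H]1C=C(CO[Si](C)(C)C(C)(C)C)C(=O)[C@@H](O)[C@@H]1C(C)C | intermediate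
22 | O7-TBS ether of the target | C/C=C(/C)C(=O)O[C@@H]1C=C(CO[Si](C)(C)C(C)(C)C)C(=O)[C@@H](OC(=O)[C@]2(C)O[C@@H]2C)[C@@H]1C(C)C | intermediate
23 | (1R,5S,6R)-5-{[(2R,3R)-2,3-dimethyloxirane-2-carbonyl]oxy}-3-(hydroxymethyl)-6-isopropyl-4-oxocyclohex-2-en-1-yl (Z)-2-methylbut-2-enoate | C/C=C(/C)C(=O)O[C@@H]1C=C(CO)C(=O)[C@@H](OC(=O)[C@]2(C)O[C@@H]2C)[C@@H]1C(C)C | target

Total step count: 14. Longest linear sequence: 10 steps (steps 5–14, from levoglucosenone).

Steps most likely to fail

Step 11. The propagating carbene may not engage the electron-poor, 1,1-disubstituted C1 methylene. Homodimerisation at the C6 vinyl group or closure onto the angelate olefin could then take over. The fallback sets out from 17 and changes the oxidation level of the substrate. Luche reduction (NaBH4, CeCl3, MeOH) gives the C2 allylic alcohol F1 as a mixture of C2 epimers. Its olefin is electron-neutral and should close with a second-generation Ru catalyst to the cyclohexenol F2. Dess–Martin oxidation of the C2 carbinol then returns to the route at 18.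

Step 12. Enolisation may drift to the γ position (C5–H), the enolate may attack the neighbouring ester, or the facial selectivity of the oxidation may be poor. The fallback sets out from 13 and installs O3 on the rigid lactone before the ring is built. LiHMDS and a sulfonyloxaziridine hydroxylate the lactone enolate anti to iPr to give the all-trans hydroxy lactone F3. TESCl/imidazole gives the TES ether F4. Addition of 14 gives the O3-TES hydroxy enone F5. Mixed-anhydride angeloylation gives the O3-TES dienone angelate F6. Ring-closing metathesis gives the O3-TES cyclohexenone F7. Selective acid cleavage of the secondary TES ether (AcOH/THF/H2O) comes back to the route at 21.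

Step 9. Double addition, lactone enolisation, or O-to-C silyl migration within 14 may erode the mono-adduct. The fallback sets out from 13 and replaces the lactone by an acyclic acyl donor. Aminolysis with MeNHOMe·HCl/i-PrMgCl gives the hydroxy Weinreb amide F8. TESCl/imidazole gives the silylated Weinreb amide F9. Reagent 14 then adds once through the chelated tetrahedral intermediate to give the O5-TES enone F10. Mild acid removal of the TES group comes back to the route at 15.

Further compounds
F1 | step 11 | C2 allylic alcohol from 17 (C2 epimers) | C=C(CO[Si](C)(C)C(C)(C)C)C(O)C[C@H](C(C)C)[C@H](OC(=O)/C(C)=C\C)C=C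
F2 | step 11 | cyclohexenol, C2 carbinol of 18 (C2 epimers) | C/C=C(/C)C(=O)O[C@@H]1C=C(CO[Si](C)(C)C(C)(C)C)C(O)C[C@@H]1C(C)C
F3 | step 12 | all-trans 3-hydroxy-4-isopropyl-5-ethenyloxolan-2-one | O=C1[C@@H](O)[C@H](C(C)C)[C@@H](C=C)O1
F4 | step 12 | O3-TES ether of F3 | O=C1[C@@H](O[Si](CC)(CC)CC)[C@H](C(C)C)[C@@H](C=C)O1
F5 | step 12 | O3-TES hydroxy enone | C=C(CO[Si](C)(C)C(C)(C)C)C(=O)[C@@H](O[Si](CC)(CC)CC)[C@H](C(C)C)[C@H](O)C=C
F6 | step 12 | O3-TES dienone angelate | C=C(CO[Si](C)(C)C(C)(C)C)C(=O)[C@@H](O[Si](CC)(CC)CC)[C@H](C(C)C)[C@H](OC(=O)/C(C)=C\C)C=C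
F7 | step 12 | O3-TES cyclohexenone (O3-TES ether of 21) | C/C=C(/C)C(=O)O[C@@H]1C=C(CO[Si](C)(C)C(C)(C)C)C(=O)[C@@H](O[Si](CC)(CC)CC)[C@@H]1C(C)C
F8 | step 9 | hydroxy Weinreb amide from 13 | CON(C)C(=O)C[C@H](C(C)C)[C@H](O)C=C
F9 | step 9 | O5-TES Weinreb amide | CON(C)C(=O)C[C@H](C(C)C)[C@H](O[Si](CC)(CC)CC)C=C
F10 | step 9 | O5-TES ether of 15 | C=C(CO[Si](C)(C)C(C)(C)C)C(=O)C[C@H](C(C)C)[C@H](O[Si](CC)(CC)CC)C=C
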